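**Retrosynthetic overview**
- Target ⇐ catalyst-controlled reduction of its 14-ketone (the only stereocentre not set in the cascade).
- 14-Keto lactone ⇐ one cationic cascade of an acyclic (4Z,7E)-10,11-epoxy-12E-en-14-one tert-butyl ester: the cyclopropane (C8–C10) forms first, the eight-membered lactone (C7–O) second, in the same flask.
- Epoxy enone ⇐ Wittig reaction of a C1–C12 epoxy aldehyde with a C13–C22 keto-ylide made from cis-3-nonen-1-ol.
- Epoxy aldehyde ⇐ Sharpless epoxidation of a (4Z,7E,10E)-trienol ⇐ Cu-alkyne allylation, Stille coupling and Lindlar reduction from pent-4-ynoic acid, (E)-1,4-dibromobut-2-ene and a hydroxypropenylstannane.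

Assumption: positions are given in fatty-acid numbering (C1 = lactone carbonyl, C22 = terminal methyl); the target is (7R,8R,10R,11R,14S).

**Step 1**
Reactants: 1 pent-4-ynoic acid
Product: 2 tert-butyl pent-4-ynoate
Conditions: isobutene (excess), conc. H2SO4 (cat.), CH2Cl2, −78 °C → rt, sealed vessel
Reagents that add atoms: 2-methylpropene (isobutene), CC(C)=C
Why: Acid-catalysed Markovnikov addition of the carboxylic acid to isobutene (tert-butyl ester formation via the tert-butyl cation) is clean, and the terminal alkyne is inert to catalytic H2SO4 in the absence of a mercury or gold salt.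

**Step 2**
Reactants: 2 tert-butyl pent-4-ynoate; 3 (E)-1,4-dibromobut-2-ene (3 equiv)
Product: 4 tert-butyl (E)-9-bromonon-7-en-4-ynoate
Conditions: CuI (20 mol %), K2CO3 (1.5 equiv), n-Bu4NBr, DMF, rt
Reagents that add atoms: none
Why: Copper(I)-catalysed allylation of a terminal alkyne (Jeffery-type Cu-acetylide SN2 coupling) joins C5 to C6 at the primary allylic carbon with the E-olefin untouched, and the excess of the symmetric dibromide keeps the second bromide free.

**Step 3**
Reactants: 4 tert-butyl (E)-9-bromonon-7-en-4-ynoate; 5 (E)-3-(tributylstannyl)prop-2-en-1-ol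
Product: 6 tert-butyl (7E,10E)-12-hydroxydodeca-7,10-dien-4-ynoate
Conditions: PdCl2(MeCN)2 (5 mol %), DMF, rt
Reagents that add atoms: none
Why: Stille allyl–vinyl cross-coupling through a π-allylpalladium intermediate forms C9–C10 at the less hindered allyl terminus with retention of the stannane E geometry, which gives the skipped (7E,10E)-diene without protecting the hydroxyl.

**Step 4**
Reactants: 6 tert-butyl (7E,10E)-12-hydroxydodeca-7,10-dien-4-ynoate
Product: 7 tert-butyl (4Z,7E,10E)-12-hydroxydodeca-4,7,10-trienoate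
Conditions: H2 (1 atm, 1 equiv uptake), Lindlar catalyst, quinoline, EtOAc, rt
Reagents that add atoms: none
Why: Lindlar semihydrogenation adds H2 syn to the only alkyne to give the 4Z-olefin, while the poisoned catalyst leaves the E-olefins, the allylic alcohol and the ester alone.

**Step 5**
Reactants: 7 tert-butyl (4Z,7E,10E)-12-hydroxydodeca-4,7,10-trienoate
Product: 8 tert-butyl (4Z,7E)-9-[(2R,3R)-3-(hydroxymethyl)oxiran-2-yl]nona-4,7-dienoate
Conditions: Ti(OiPr)4 (10 mol %), D-(−)-diisopropyl tartrate (12 mol %), t-BuOOH (2 equiv, decane), 4 Å MS, CH2Cl2, −20 °C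
Reagents that add atoms: tert-butyl hydroperoxide, CC(C)(C)OO
Why: Sharpless asymmetric epoxidation is hydroxyl-directed so only the allylic 10,11-olefin reacts, and the D-(−)-tartrate complex delivers oxygen to the face that gives the trans-(10R,11R) epoxide (the 2R,3R epoxy alcohol, as for E-2-alkenols in general).

**Step 6**
Reactants: 9 (Z)-non-3-en-1-ol
Product: 10 (Z)-non-3-enoic acid
Conditions: CrO3, H2SO4, H2O/acetone (Jones), 0 °C
Reagents that add atoms: water, O
Why: Jones oxidation takes the primary alcohol through the aldehyde hydrate to the acid at 0 °C in acid, conditions under which a Z-β,γ-olefin does not migrate (as in the preparation of cis-3-hexenoic acid from cis-3-hexenol).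

**Step 7**
Reactants: 10 (Z)-non-3-enoic acid
Product: 12 (Z)-1-(triphenyl-λ5-phosphanylidene)dec-4-en-2-one, via N-acylimidazole 11 (not isolated)
Conditions: CDI (1.1 equiv), THF, rt; then add to Ph3P=CH2 (2.1 equiv, from Ph3PCH3Br and n-BuLi), THF, −78 → 0 °C
Reagents that add atoms: 1,1'-carbonyldiimidazole (imidazole ring of 11), O=C(n1ccnc1)n1ccnc1; methyltriphenylphosphonium bromide (as its ylide), C[P+](c1ccccc1)(c1ccccc1)c1ccccc1.[Br-]
Why: C-Acylation of methylenetriphenylphosphorane by an N-acylimidazole (ylide acylation then proton transfer) gives the ketone-stabilised ylide, and addition at −78 °C is expected to outrun α-deprotonation so the Z-β,γ-olefin stays in place.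

**Step 8**
Reactants: 8 tert-butyl (4Z,7E)-9-[(2R,3R)-3-(hydroxymethyl)oxiran-2-yl]nona-4,7-dienoate; 12 (Z)-1-(triphenyl-λ5-phosphanylidene)dec-4-en-2-one (1.5 equiv)
Product: 14 tert-butyl (4Z,7E)-9-{(2R,3R)-3-[(1E,5Z)-3-oxoundeca-1,5-dien-1-yl]oxiran-2-yl}nona-4,7-dienoate, via epoxy aldehyde 13 (not isolated)
Conditions: TEMPO (10 mol %), PhI(OAc)2 (1.1 equiv), CH2Cl2, rt; then 12, rt → 35 °C
Reagents that add atoms: none
Why: TEMPO/PhI(OAc)2 oxidation gives the labile epoxy aldehyde without base, and the in-situ Wittig reaction with the ketone-stabilised ylide gives the E-enone (C12=C13) under neutral conditions that spare the epoxide and the β,γ-unsaturated ketone.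

**Step 9**
Reactants: 14 tert-butyl (4Z,7E)-9-{(2R,3R)-3-[(1E,5Z)-3-oxoundeca-1,5-dien-1-yl]oxiran-2-yl}nona-4,7-dienoate
Product: 15 (5Z,8R)-8-{(1R,2R)-2-[(1R,2E,6Z)-1-hydroxy-4-oxododeca-2,6-dien-1-yl]cyclopropyl}-3,4,7,8-tetrahydro-2H-oxocin-2-one
Conditions: BF3·OEt2 (0.5 equiv), CH2Cl2 (2 mM), −78 → −40 °C; Et3N, then aq. NaHCO3
Reagents that add atoms: none
Why: Proposed new method: BF3 activates the epoxide while the electron-poor enone blocks ionisation at C11, so the 7E-olefin opens C10–O from the back (inversion at C10, C11–O retained as the 11R carbinol) to give the trans-cyclopropylcarbinyl cation, and the tert-butyl ester carbonyl, held near C7 by the 4Z-olefin, traps C7 anti to the new C8–C10 bond and loses isobutene, so 7R, 8R and 10R are all relayed from the epoxide (the 7E geometry is chosen because anti addition across a 7Z-olefin would give the C7 epimer); the closest known reaction type is the epoxide-initiated homoallyl-to-cyclopropylcarbinyl cation cyclisation terminated by an ester to give cyclopropyl δ-lactones, with the i-steroid rearrangement as the model for anti capture, here extended to an eight-membered lactone.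

**Step 10**
Reactants: 15 (5Z,8R)-8-{(1R,2R)-2-[(1R,2E,6Z)-1-hydroxy-4-oxododeca-2,6-dien-1-yl]cyclopropyl}-3,4,7,8-tetrahydro-2H-oxocin-2-one
Product: 16 target
Conditions: (R)-2-methyl-CBS-oxazaborolidine (0.3 equiv), catecholborane (3 equiv), toluene/CH2Cl2, −78 °C; MeOH, then pH 7 buffer
Reagents that add atoms: none
Why: Corey–Bakshi–Shibata reduction, in which the (R)-oxazaborolidine binds the ketone with the alkenyl arm as the large group and delivers hydride to give the 14S allylic alcohol (the sense known for 15-keto prostaglandin enones), while catecholborane at −78 °C does not touch the lactone or the olefins.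

**Compound list**
1 | pent-4-ynoic acid | C#CCCC(=O)O | starting material
2 | tert-butyl pent-4-ynoate | C#CCCC(=O)OC(C)(C)C | intermediate
3 | (E)-1,4-dibromobut-2-ene | BrC/C=C/CBr | starting material
4 | tert-butyl (E)-9-bromonon-7-en-4-ynoate | BrC/C=C/CC#CCCC(=O)OC(C)(C)C | intermediate
5 | (E)-3-(tributylstannyl)prop-2-en-1-ol | CCCC[Sn](CCCC)(CCCC)/C=C/CO | starting material
6 | tert-butyl (7E,10E)-12-hydroxydodeca-7,10-dien-4-ynoate | OC/C=C/C/C=C/CC#CCCC(=O)OC(C)(C)C | intermediate
7 | tert-butyl (4Z,7E,10E)-12-hydroxydodeca-4,7,10-trienoate | OC/C=C/C/C=C/C/C=C\CCC(=O)OC(C)(C)C | intermediate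
8 | tert-butyl (4Z,7E)-9-[(2R,3R)-3-(hydroxymethyl)oxiran-2-yl]nona-4,7-dienoate | OC[C@H]1O[C@@H]1C/C=C/C/C=C\CCC(=O)OC(C)(C)C | intermediate
9 | (Z)-non-3-en-1-ol (cis-3-nonen-1-ol) | CCCCC/C=C\CCO | starting material
10 | (Z)-non-3-enoic acid | CCCCC/C=C\CC(=O)O | intermediate
11 | 1-[(Z)-non-3-enoyl]-1H-imidazole | CCCCC/C=C\CC(=O)n1ccnc1 | intermediate
12 | (Z)-1-(triphenyl-λ5-phosphanylidene)dec-4-en-2-one | CCCCC/C=C\CC(=O)C=P(c1ccccc1)(c1ccccc1)c1ccccc1 | intermediate
13 | tert-butyl (4Z,7E)-9-[(2R,3S)-3-formyloxiran-2-yl]nona-4,7-dienoate | O=C[C@H]1O[C@@H]1C/C=C/C/C=C\CCC(=O)OC(C)(C)C | intermediate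
14 | tert-butyl (4Z,7E)-9-{(2R,3R)-3-[(1E,5Z)-3-oxoundeca-1,5-dien-1-yl]oxiran-2-yl}nona-4,7-dienoate | CCCCC/C=C\CC(=O)/C=C/[C@H]1O[C@@H]1C/C=C/C/C=C\CCC(=O)OC(C)(C)C | intermediate
15 | (5Z,8R)-8-{(1R,2R)-2-[(1R,2E,6Z)-1-hydroxy-4-oxododeca-2,6-dien-1-yl]cyclopropyl}-3,4,7,8-tetrahydro-2H-oxocin-2-one | CCCCC/C=C\CC(=O)/C=C/[C@@H](O)[C@@H]1C[C@H]1[C@H]1C/C=C\CCC(=O)O1 | intermediate
16 | (5Z,8R)-8-{(1R,2R)-2-[(1R,2E,4S,6Z)-1,4-dihydroxydodeca-2,6-dien-1-yl]cyclopropyl}-3,4,7,8-tetrahydro-2H-oxocin-2-one | CCCCC/C=C\C[C@H](O)/C=C/[C@@H](O)[C@@H]1C[C@H]1[C@H]1C/C=C\CCC(=O)O1 | target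

**Totals**
Total step count: 10. Longest linear sequence: 8 (steps 1–5 and 8–10, from pent-4-ynoic acid).

**Steps most likely to fail**

Step 9 is the main risk. The eight-membered closure at C7 may lose to proton loss from the doubly allylic C6, to fluoride capture, or to participation of the 4Z-olefin (second cyclopropane, then γ-lactone). The fallback sets out from 14 and separates the two ring closures. Solvolysis in HFIP–H2O (95:5, 0 °C) lets water end the same epoxide-triggered cyclopropanation at C7, with the same anti stereochemistry, to give tert-butyl (4Z,7R)-7-hydroxy-7-{(1R,2R)-2-[(1R,2E,6Z)-1-hydroxy-4-oxododeca-2,6-dien-1-yl]cyclopropyl}hept-4-enoate F1. TMSOTf/2,6-lutidine (CH2Cl2, 0 °C, then pH 7 buffer–MeOH) removes the tert-butyl group without free strong acid to give (4Z,7R)-7-hydroxy-7-{(1R,2R)-2-[(1R,2E,6Z)-1-hydroxy-4-oxododeca-2,6-dien-1-yl]cyclopropyl}hept-4-enoic acid F2. Shiina lactonisation (MNBA, DMAP, toluene, 1 mM) then closes the Z-olefin-assisted eight-membered ring on the C7 hydroxyl; acylation of the C11 hydroxyl would need an eleven-membered ring across the trans-cyclopropane. This comes back to the route at 15.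

Step 7 is the second risk, because the basic ylide may deprotonate the β,γ-unsaturated acyl imidazole and move the Z-olefin into conjugation. The fallback sets out from 10 and avoids any basic carbon nucleophile. Oxalyl chloride (cat. DMF, CH2Cl2, 0 °C) gives (Z)-non-3-enoyl chloride F3. Diazomethane (Et2O, 0 °C) gives (Z)-1-diazodec-4-en-2-one F4. Aqueous HBr (Et2O, 0 °C) gives (Z)-1-bromodec-4-en-2-one F5. PPh3 (toluene, rt) gives [(Z)-2-oxodec-4-en-1-yl]triphenylphosphonium bromide F6, and aqueous Na2CO3 returns to the route at 12.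

Step 3 is the third risk, since the π-allylpalladium unit next to the propargylic C6 may eliminate or couple at the branched terminus. The fallback sets out from 4 and replaces the cross-coupling by a second copper-acetylide allylation. Propargyl alcohol (CuI, K2CO3, n-Bu4NBr, DMF, rt) gives tert-butyl (E)-12-hydroxydodec-7-ene-4,10-diynoate F7. Chromium(II) sulfate in DMF–H2O then reduces only the alkyne that carries the α-hydroxyl to the E-allylic alcohol, leaving the isolated 4-yne, and comes back to the route at 6.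

**Further compounds**
F1 | step 9 | tert-butyl (4Z,7R)-7-hydroxy-7-{(1R,2R)-2-[(1R,2E,6Z)-1-hydroxy-4-oxododeca-2,6-dien-1-yl]cyclopropyl}hept-4-enoate | CCCCC/C=C\CC(=O)/C=C/[C@@H](O)[C@@H]1C[C@H]1[C@H](O)C/C=C\CCC(=O)OC(C)(C)C
F2 | step 9 | (4Z,7R)-7-hydroxy-7-{(1R,2R)-2-[(1R,2E,6Z)-1-hydroxy-4-oxododeca-2,6-dien-1-yl]cyclopropyl}hept-4-enoic acid | CCCCC/C=C\CC(=O)/C=C/[C@@H](O)[C@@H]1C[C@H]1[C@H](O)C/C=C\CCC(=O)O
F3 | step 7 | (Z)-non-3-enoyl chloride | CCCCC/C=C\CC(=O)Cl
F4 | step 7 | (Z)-1-diazodec-4-en-2-one | CCCCC/C=C\CC(=O)C=[N+]=[N-]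
F5 | step 7 | (Z)-1-bromodec-4-en-2-one | CCCCC/C=C\CC(=O)CBr
F6 | step 7 | [(Z)-2-oxodec-4-en-1-yl]triphenylphosphonium bromide | CCCCC/C=C\CC(=O)C[P+](c1ccccc1)(c1ccccc1)c1ccccc1.[Br-]
F7 | step 3 | tert-butyl (E)-12-hydroxydodec-7-ene-4,10-diynoate | OCC#CC/C=C/CC#CCCC(=O)OC(C)(C)C
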